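**Assumption:** locants follow the 1,2-dihydronaphthalene core (C1 bears the pyranone, C2 the saturated CO2H, C3 the vinylic CO2H); read this way the given SMILES is the trans-(1R,2S) isomer.

## Retrosynthetic overview

1. The pyranone is disconnected at its C–O bonds: oxygen insertion into a 3,4,5-trihydroxyphenyl ring (intradiol cleavage), then lactonisation of the resulting 2-hydroxymuconic acid; a final O-demethylation frees the catechol.
2. The pyrogallol lignan comes from its tribenzyl ether, itself from an acyl oxazolidinone by auxiliary removal.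
3. The dihydronaphthalene ring is closed by Friedel–Crafts attack (C1–C8a) on a benzylic cation, with the C2 centre directing C1 trans.
4. The cyclisation precursor comes from an Evans syn-aldol (sets C2) between 3,4,5-tris(benzyloxy)benzaldehyde and the imide of a Stobbe half-ester made from 3,4-dimethoxybenzaldehyde and di-tert-butyl succinate.
5. Ring order: carbocyclic ring B of the dihydronaphthalene first (step 4), pyranone ring last (step 7).

## Route

Step 1
Reactants: 1 3,4-dimethoxybenzaldehyde; 2 di-tert-butyl succinate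
Product: 3 (3E)-3-(tert-butoxycarbonyl)-4-(3,4-dimethoxyphenyl)but-3-enoic acid
Conditions: KOtBu, tBuOH, 80 °C; then 1 M HCl
Reagents that add atoms: none
Why: Stobbe condensation, in which the aldolate lactonises onto the distal ester and E1cB opening gives the (E)-arylidene half-ester with the free acid on the CH2 arm; no stereocentre is formed.

Step 2
Reactants: 3 (3E)-3-(tert-butoxycarbonyl)-4-(3,4-dimethoxyphenyl)but-3-enoic acid; 4 (R)-4-benzyl-1,3-oxazolidin-2-one
Product: 6 (4R)-4-benzyl-3-[(3E)-3-(tert-butoxycarbonyl)-4-(3,4-dimethoxyphenyl)but-3-enoyl]-1,3-oxazolidin-2-one, via mixed pivalic anhydride 5 (not isolated)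
Conditions: PivCl, Et3N, THF, −20 °C; then 4, LiCl, −20 °C to rt
Reagents that add atoms: none
Why: Mixed-anhydride N-acylation of the oxazolidinone (LiCl/Et3N protocol) occurs at the unhindered carbonyl of the anhydride; no stereocentre is formed and the alkene stays in conjugation with arene and ester.

Step 3
Reactants: 6 (4R)-4-benzyl-3-[(3E)-3-(tert-butoxycarbonyl)-4-(3,4-dimethoxyphenyl)but-3-enoyl]-1,3-oxazolidin-2-one; 7 3,4,5-tris(benzyloxy)benzaldehyde
Product: 9 (4R)-4-benzyl-3-[(2R,3E)-3-(tert-butoxycarbonyl)-4-(3,4-dimethoxyphenyl)-2-{(R)-hydroxy[3,4,5-tris(benzyloxy)phenyl]methyl}but-3-enoyl]-1,3-oxazolidin-2-one, via dibutylboron Z-enolate 8 (not isolated)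
Conditions: Bu2BOTf, iPr2NEt, CH2Cl2, −78 to 0 °C; then 7, −78 to 0 °C; pH 7 buffer, MeOH, H2O2, 0 °C
Reagents that add atoms: none
Why: Evans syn-aldol reaction, in which the Z(O)-boron enolate reacts at its α-carbon through a Zimmerman–Traxler chair with the auxiliary benzyl group shielding one face, setting C2 (R, the future 2S centre) and the carbinol centre.

Step 4
Reactants: 9 the syn-aldol adduct
Product: 11 (1R,2S)-2-{[(4R)-4-benzyl-2-oxo-1,3-oxazolidin-3-yl]carbonyl}-6,7-dimethoxy-1-[3,4,5-tris(benzyloxy)phenyl]-1,2-dihydronaphthalene-3-carboxylic acid, via cyclised tert-butyl ester 10 (not isolated)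
Conditions: TFA/CH2Cl2 (1:3), 0 °C to rt
Reagents that add atoms: none
Why: Ionisation of the electron-rich benzylic alcohol gives a cation that the cis-disposed dimethoxyarene captures para to a methoxy group (intramolecular Friedel–Crafts alkylation) anti to the C2 acyl group, giving the trans ring and C1 (R), while TFA also cleaves the tert-butyl ester.

Step 5
Reactants: 11 the acyl oxazolidinone acid
Product: 13 (1R,2S)-6,7-dimethoxy-1-[3,4,5-tris(benzyloxy)phenyl]-1,2-dihydronaphthalene-2,3-dicarboxylic acid, via peroxy acid 12 (not isolated)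
Conditions: LiOH, H2O2, THF/H2O (3:1), 0 °C; then Na2SO3; then 1 M HCl
Reagents that add atoms: hydrogen peroxide OO
Why: Evans hydroperoxide cleavage, in which LiOOH attacks the exocyclic imide carbonyl selectively and sulfite reduces the peracid; the C3 carboxylate lowers the acidity of C2–H, so the trans stereocentres are kept and the auxiliary is recovered.

Step 6
Reactants: 13 the tribenzyl ether diacid
Product: 14 (1R,2S)-6,7-dimethoxy-1-(3,4,5-trihydroxyphenyl)-1,2-dihydronaphthalene-2,3-dicarboxylic acid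
Conditions: BCl3, C6HMe5, CH2Cl2, −78 °C; then H2O/THF
Reagents that add atoms: none
Why: Lewis-acid debenzylation of aryl benzyl ethers with pentamethylbenzene as a non-basic benzyl-cation scavenger proceeds at −78 °C, where the aryl methyl ethers, the conjugated alkene and both stereocentres are untouched.

Step 7
Reactants: 14 the pyrogallol diacid
Product: 16 (1R,2S)-1-(6-carboxy-2-oxo-2H-pyran-4-yl)-6,7-dimethoxy-1,2-dihydronaphthalene-2,3-dicarboxylic acid, via hydroxymuconic acid 15 (not isolated)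
Conditions: Fe(OTf)3 (10 mol %), tris(2-pyridylmethyl)amine (11 mol %), 2,6-lutidine (20 mol %), O2 (1 atm), MeCN/H2O (9:1), 25 °C; then 2 M HCl, 40 °C
Reagents that add atoms: dioxygen O=O
Why: Proposed new method: the free pyrogallol (the dimethoxy ring cannot chelate) binds trivalent iron as a catecholate with semiquinone character, O2 adds at a ring carbon to give an iron alkylperoxo species, Criegee-type acyl migration inserts oxygen between two oxygenated carbons to give the hydroxymuconic anhydride, iron-bound hydroxide opens it, and on acidification the enol (through its 2-oxo tautomer) lactonises onto the Z-acrylic acid to close the 6-carboxy-2-pyranone; the symmetric 5-substituted pyrogallol allows only one regiochemical outcome and no stereocentre is touched; the closest known reactions are the intradiol (catechol 1,2-dioxygenase-type) cleavage of 3,5-di-tert-butylcatechol by tris(2-pyridylmethyl)amine complexes of trivalent iron under O2 and the acid lactonisation of 2-hydroxymuconic acids to 2-pyranone-6-carboxylic acids, neither yet shown as a catalytic cleavage of a pyrogallol in a polyfunctional substrate.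

Step 8
Reactants: 16 the pyranone dimethyl ether
Product: 17 (1R,2S)-1-(6-carboxy-2-oxo-2H-pyran-4-yl)-6,7-dihydroxy-1,2-dihydronaphthalene-2,3-dicarboxylic acid (target)
Conditions: BBr3, CH2Cl2, −78 °C to rt; then H2O
Reagents that add atoms: none
Why: BBr3 demethylation of the catechol dimethyl ether (O-complexation, then bromide attack on methyl) is non-basic, so the pyranone, the acids and the acid-stable trans C1/C2 centres survive.

## Compound list

1 | 3,4-dimethoxybenzaldehyde | COc1ccc(C=O)cc1OC | starting material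
2 | di-tert-butyl succinate | CC(C)(C)OC(=O)CCC(=O)OC(C)(C)C | starting material
3 | (3E)-3-(tert-butoxycarbonyl)-4-(3,4-dimethoxyphenyl)but-3-enoic acid | COc1ccc(/C=C(\CC(=O)O)C(=O)OC(C)(C)C)cc1OC | intermediate
4 | (R)-4-benzyl-1,3-oxazolidin-2-one | O=C1N[C@H](Cc2ccccc2)CO1 | starting material
5 | mixed anhydride of 3 with pivalic acid | COc1ccc(/C=C(\CC(=O)OC(=O)C(C)(C)C)C(=O)OC(C)(C)C)cc1OC | intermediate (not isolated)
6 | (4R)-4-benzyl-3-[(3E)-3-(tert-butoxycarbonyl)-4-(3,4-dimethoxyphenyl)but-3-enoyl]-1,3-oxazolidin-2-one | COc1ccc(/C=C(\CC(=O)N2[C@H](Cc3ccccc3)COC2=O)C(=O)OC(C)(C)C)cc1OC | intermediate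
7 | 3,4,5-tris(benzyloxy)benzaldehyde | O=Cc1cc(OCc2ccccc2)c(OCc2ccccc2)c(OCc2ccccc2)c1 | starting material
8 | dibutylboron (Z)-enolate of 6 | CCCCB(CCCC)O/C(=C\C(=C/c1ccc(OC)c(OC)c1)C(=O)OC(C)(C)C)N1[C@H](Cc2ccccc2)COC1=O | intermediate (not isolated)
9 | (4R)-4-benzyl-3-[(2R,3E)-3-(tert-butoxycarbonyl)-4-(3,4-dimethoxyphenyl)-2-{(R)-hydroxy[3,4,5-tris(benzyloxy)phenyl]methyl}but-3-enoyl]-1,3-oxazolidin-2-one | O[C@@H](c1cc(OCc2ccccc2)c(OCc2ccccc2)c(OCc2ccccc2)c1)[C@@H](/C(=C\c1ccc(OC)c(OC)c1)C(=O)OC(C)(C)C)C(=O)N1[C@H](Cc2ccccc2)COC1=O | intermediate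
10 | tert-butyl (1R,2S)-2-{[(4R)-4-benzyl-2-oxo-1,3-oxazolidin-3-yl]carbonyl}-6,7-dimethoxy-1-[3,4,5-tris(benzyloxy)phenyl]-1,2-dihydronaphthalene-3-carboxylate | CC(C)(C)OC(=O)C1=Cc2cc(OC)c(OC)cc2[C@@H](c2cc(OCc3ccccc3)c(OCc3ccccc3)c(OCc3ccccc3)c2)[C@@H]1C(=O)N4[C@H](Cc5ccccc5)COC4=O | intermediate (not isolated)
11 | (1R,2S)-2-{[(4R)-4-benzyl-2-oxo-1,3-oxazolidin-3-yl]carbonyl}-6,7-dimethoxy-1-[3,4,5-tris(benzyloxy)phenyl]-1,2-dihydronaphthalene-3-carboxylic acid | O=C(O)C1=Cc2cc(OC)c(OC)cc2[C@@H](c2cc(OCc3ccccc3)c(OCc3ccccc3)c(OCc3ccccc3)c2)[C@@H]1C(=O)N4[C@H](Cc5ccccc5)COC4=O | intermediate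
12 | (1R,2S)-3-carboxy-6,7-dimethoxy-1-[3,4,5-tris(benzyloxy)phenyl]-1,2-dihydronaphthalene-2-carboperoxoic acid | O=C(O)C1=Cc2cc(OC)c(OC)cc2[C@@H](c2cc(OCc3ccccc3)c(OCc3ccccc3)c(OCc3ccccc3)c2)[C@@H]1C(=O)OO | intermediate (not isolated)
13 | (1R,2S)-6,7-dimethoxy-1-[3,4,5-tris(benzyloxy)phenyl]-1,2-dihydronaphthalene-2,3-dicarboxylic acid | O=C(O)C1=Cc2cc(OC)c(OC)cc2[C@@H](c2cc(OCc3ccccc3)c(OCc3ccccc3)c(OCc3ccccc3)c2)[C@@H]1C(=O)O | intermediate
14 | (1R,2S)-6,7-dimethoxy-1-(3,4,5-trihydroxyphenyl)-1,2-dihydronaphthalene-2,3-dicarboxylic acid | O=C(O)C1=Cc2cc(OC)c(OC)cc2[C@@H](c2cc(O)c(O)c(O)c2)[C@@H]1C(=O)O | intermediate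
15 | (2E,4Z)-4-[(1R,2S)-2,3-dicarboxy-6,7-dimethoxy-1,2-dihydronaphthalen-1-yl]-2-hydroxyhexa-2,4-dienedioic acid | O=C(O)C1=Cc2cc(OC)c(OC)cc2[C@@H](C(=C/C(=O)O)/C=C(/O)C(=O)O)[C@@H]1C(=O)O | intermediate (not isolated)
16 | (1R,2S)-1-(6-carboxy-2-oxo-2H-pyran-4-yl)-6,7-dimethoxy-1,2-dihydronaphthalene-2,3-dicarboxylic acid | O=C(O)C1=Cc2cc(OC)c(OC)cc2[C@@H](c2cc(C(=O)O)oc(=O)c2)[C@@H]1C(=O)O | intermediate
17 | (1R,2S)-1-(6-carboxy-2-oxo-2H-pyran-4-yl)-6,7-dihydroxy-1,2-dihydronaphthalene-2,3-dicarboxylic acid | O=C(O)C1=Cc2cc(O)c(O)cc2[C@@H](c2cc(C(=O)O)oc(=O)c2)[C@@H]1C(=O)O | target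

## Step count and risk

Total step count: 8. Longest linear sequence: 8 steps (fully linear, 1 to 17).

**Step 7 (the new reaction).** The likely failures are outer-sphere oxidation to a free hydroxy-quinone that dimerises or dehydrogenates the dihydronaphthalene, and catalyst inhibition by the carboxylates. The fallback uses known stoichiometric chemistry and sets out from 14. o-Chloranil in Et2O/MeCN at −40 °C dehydrogenates the pyrogallol to the hydroxy-ortho-quinone (1R,2S)-1-(5-hydroxy-3,4-dioxocyclohexa-1,5-dien-1-yl)-6,7-dimethoxy-1,2-dihydronaphthalene-2,3-dicarboxylic acid F1. Without isolation, mCPBA in CH2Cl2 at 0 °C performs a Baeyer–Villiger oxygen insertion between the two carbonyls to give the seven-membered hydroxymuconic anhydride F2. Warming in THF/2 M HCl hydrolyses the anhydride and relactonises it to the pyranone, rejoining the route at 16.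

**Step 4 (cation cyclisation).** The risks are E1 loss of the C2 proton to an achiral bis-arylidene, capture of the cation by the tert-butyl ester (lactone), and partial loss of benzyl ethers in TFA. The fallback separates ionisation from ester cleavage and sets out from 9. Ac2O/pyridine at 0 °C gives the benzylic acetate F3, which ionises with Sc(OTf)3 (5 mol %) in CH2Cl2 at −20 °C. Ring closure then occurs with the tert-butyl ester intact, rejoining the route at 10, which brief TFA treatment converts to 11 as before.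

**Step 5 (auxiliary removal).** The imide is hindered and the substrate carries an acidic, oxidisable C2–H, so endocyclic cleavage, epimerisation or aromatisation under basic peroxide are possible. The fallback avoids base and peroxide and sets out from 11. In THF/aqueous NaOAc–AcOH buffer (pH 5.5) at 45 °C the neighbouring C3 carboxylate attacks the imide carbonyl intramolecularly, expelling 4 and forming the cyclic anhydride (1R,2S)-6,7-dimethoxy-1-[3,4,5-tris(benzyloxy)phenyl]-1,2-dihydronaphthalene-2,3-dicarboxylic anhydride F4. This hydrolyses in the same medium to the diacid, rejoining the route at 13.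

Further compounds
F1 | step 7 | (1R,2S)-1-(5-hydroxy-3,4-dioxocyclohexa-1,5-dien-1-yl)-6,7-dimethoxy-1,2-dihydronaphthalene-2,3-dicarboxylic acid | O=C(O)C1=Cc2cc(OC)c(OC)cc2[C@@H](C2=CC(=O)C(=O)C(O)=C2)[C@@H]1C(=O)O
F2 | step 7 | (1R,2S)-1-(6-hydroxy-2,7-dioxo-2,7-dihydrooxepin-4-yl)-6,7-dimethoxy-1,2-dihydronaphthalene-2,3-dicarboxylic acid | O=C(O)C1=Cc2cc(OC)c(OC)cc2[C@@H](C2=CC(=O)OC(=O)C(O)=C2)[C@@H]1C(=O)O
F3 | step 4 | (4R)-3-[(2R,3E)-2-{(R)-acetoxy[3,4,5-tris(benzyloxy)phenyl]methyl}-3-(tert-butoxycarbonyl)-4-(3,4-dimethoxyphenyl)but-3-enoyl]-4-benzyl-1,3-oxazolidin-2-one | CC(=O)O[C@@H](c1cc(OCc2ccccc2)c(OCc2ccccc2)c(OCc2ccccc2)c1)[C@@H](/C(=C\c1ccc(OC)c(OC)c1)C(=O)OC(C)(C)C)C(=O)N1[C@H](Cc2ccccc2)COC1=O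
F4 | step 5 | (1R,2S)-6,7-dimethoxy-1-[3,4,5-tris(benzyloxy)phenyl]-1,2-dihydronaphthalene-2,3-dicarboxylic anhydride | O=C3C1=Cc2cc(OC)c(OC)cc2[C@@H](c2cc(OCc4ccccc4)c(OCc4ccccc4)c(OCc4ccccc4)c2)[C@@H]1C(=O)O3
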